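The numbers in the tables stem from a simulated flask for an exercise, noise included.

the same everywhere: starting material 0.30 M; free catalyst 0.30 mM

|  | partner | impurity | remark | time |
|---|---|---|---|---|
| spring | 0.90 M | 5.9 µM | run made earlier |  |
| midnight | 0.90 M | 550 µM | run made earlier |  |
| blue | 0.900 M | 10 µM |  | 8.0 h |
| violet | 0.900 M | 30 µM |  | 8.0 h |
| teal | 0.900 M | 100 µM |  | 8.0 h |
| red | 0.900 M | 300 µM |  | 8.0 h |
| grey | 0.900 M | 800 µM |  | 8.0 h |

| run | time / h | target / % |
|---|---|---|
| spring | 0.333 | 9 |
| spring | 0.833 | 19 |
| spring | 1.50 | 37 |
| spring | 2.50 | 54 |
| spring | 3.00 | 61 |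
| spring | 4.00 | 73 |
| spring | 6.00 | 88 |
| midnight | 0.833 | 0 |
| midnight | 1.50 | 2 |
| midnight | 2.50 | 0 |
| midnight | 3.00 | 2 |
| midnight | 4.00 | 0 |
| midnight | 5.00 | 0 |
| midnight | 6.00 | 0 |

(scatter of a reading: 1.5 percentage points)

- what was read earlier has a scatter of 1.5 percentage points, one standard deviation
- "hardly changes" means that all values lie within two and a half points (for a concentration: within two and a half percent of the largest)

1. amount of target at the end, in percent of the starting material charged for blue, violet, teal, red, grey, in this order
2. how that number moves from the first to the last of them (rises all the way / falls all the way / hardly changes / falls, then rises / rises, then falls)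

1. The spring run, with 5.9 µM of impurity against 0.30 mM of free catalyst, held 73% target after 4.00 h. Read as a pseudo-first-order loss of starting material, that reading gives a rate constant k of 0.327 h⁻¹. The midnight run, with 550 µM of impurity, more than its catalyst, read 0% after 6.00 h.

2. The reckoning here assumes that one impurity removes one free catalyst, and that k scales with the difference [free catalyst] − [impurity]. The spring k then folds into one number, 2.67, called the clean depth D: the number of e-foldings of the starting material reckoned for the whole charged catalyst over 8.0 h. A flask then has the depth D(1 − [impurity]/[free catalyst]), and its target is one minus the exponential of minus that depth.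

3. This gives 92.4% for blue, 91.0% for violet and 83.1% for teal. In red the impurity equals the catalyst, so the depth is 0. Grey has 2.67 impurity per catalyst, so the reckoning leaves it no working catalyst either.

4. One number is tested on the spring curve itself. The reading at 0.833 h gives k = 0.253 h⁻¹, and the reading at 6.00 h gives 0.353 h⁻¹, which is higher. With the later k, teal comes to 85.4%, so the drift is worth 2.2 percentage points there.

5. The forecast gives 93%, 91%, 83%, 3% and 0%, a row that falls all the way. It stands 0.56 points above this reckoning for blue and puts 3% in red, where this reckoning has a depth of zero. Its own caution reads: “The stoichiometry is an assumption.”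

    free catalyst + impurity → spent catalyst (k = 50000 M⁻¹ min⁻¹)
    starting material + catalyst intermediate A ⇌ catalyst intermediate B (K = 0.630 M⁻¹, k = 63.0 M⁻¹ min⁻¹)
    catalyst intermediate B → free catalyst + target (k = 63.0 min⁻¹)
    partner + free catalyst → catalyst intermediate A (k = 17.0 M⁻¹ min⁻¹)

The flask gives 93.6%, 92.0%, 83.1%, 0.782% and 0.0479%, a row that falls all the way. Teal holds 33.3% of its catalyst as spent catalyst at 8.00 h, against 33.3% impurity per catalyst charged. The clean depth D of 2.67 gives teal a depth of 1.78, hence 83.1% against 83.1%. On violet the same D gives 91.0%, and violet stands at 92.0%.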